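**Retrosynthetic overview**
- Target 15 ← hydrogenolysis of the 4'-O-benzyl ether of 14 ← O-sulfation of 3-OH and 7-OH of 4'-O-benzylkaempferol 12 (5-OH stays free, hydrogen-bonded to C4=O) ← methanolysis of 3-benzoate 11.
- Ring C is the only ring built: C4–C4a and O1–C2 are made in one thermal condensation of phloroglucinol 8 with the α-benzoyloxy aroylacetate 7. Rings A and B are bought.
- Structural feature: ring A (C4a, C5, C6, C7, C8, C8a) carries oxygen on C5, C7 and C8a (O1), so it is phloroglucinol, whose three free ring carbons are equivalent. Acylation at any of them gives the same C4–C4a bond; the two flanking oxygens become O1 and 5-OH, the remote one 7-OH.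
- 7 ← α-benzoyloxylation of β-keto ester 4, as its potassium enolate 6, with dibenzoyl peroxide 5 ← Claisen condensation of 4'-benzyloxyacetophenone 1 with diethyl carbonate 2.

Key step: step 3

Remark: the aryl hydrogen sulfates 13–15 are written as free acids to match the target. In the flask they would be potassium (or pyridinium) salts, and the acid form of 15 would be released only in the last work-up on a cold H+ resin. Phenolate salts formed in basic steps are likewise written as the neutral phenols.

**Step 1**
Reactants: 1 1-[4-(benzyloxy)phenyl]ethan-1-one; 2 diethyl carbonate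
Product: 4 ethyl 3-[4-(benzyloxy)phenyl]-3-oxopropanoate, via sodium enolate 3 (not isolated)
Conditions: NaH (2.5 equiv), (EtO)2CO (3 equiv), THF, reflux; then 1 M HCl, 0 °C
Reagents that add atoms: none
Why: Claisen condensation of the ketone enolate with a carbonate that has no α-hydrogen; irreversible deprotonation of the product to enolate 3 should drive it to completion, and the benzyl ether is inert to NaH.

**Step 2**
Reactants: 4 ethyl 3-[4-(benzyloxy)phenyl]-3-oxopropanoate; 5 dibenzoyl peroxide
Product: 7 racemic ethyl 2-(benzoyloxy)-3-[4-(benzyloxy)phenyl]-3-oxopropanoate, via potassium enolate 6 (not isolated)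
Conditions: KOtBu (1.0 equiv), THF, 0 °C, 15 min; then (PhCO2)2 (1.0 equiv, dried) in THF, 0 °C → rt; 1 M HCl
Reagents that add atoms: none
Why: Enolate α-benzoyloxylation, in which the carbon of the fully formed potassium enolate 6 attacks the peroxide O–O bond and expels benzoate, as known for malonates and β-keto esters; the new stereocentre forms racemic and needs no control because it becomes sp2 C3 in step 3, and one equivalent of base and peroxide at 0 °C should leave no free alkoxide to attack the peroxide and should limit a second oxygenation.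

**Step 3**
Reactants: 7 racemic ethyl 2-(benzoyloxy)-3-[4-(benzyloxy)phenyl]-3-oxopropanoate; 8 phloroglucinol (anhydrous)
Product: 11 3-(benzoyloxy)-4'-benzyloxy-5,7-dihydroxyflavone, via acylketene 9 (not isolated), via acylphloroglucinol diketone 10 (not isolated)
Conditions: 8 (1.5 equiv), neat melt, 240 °C, Ar stream, 20–30 min (or microwave, 240 °C, 5 min); no catalyst
Reagents that add atoms: none
Why: At about 240 °C the enol of 7 loses ethanol to give acylketene 9, which acylates a ring carbon of 8 (directly, or by O-acylation and Fries shift) to form C4–C4a in diketone 10; an ortho hydroxyl of 10 then adds to the aryl ketone carbon and water is lost, forming O1–C2 and the pyranone. The closest known reaction is the Mentzer thermal pyrone synthesis, by which phloroglucinol and aroylacetic esters, 2-substituted ones included, give 5,7-dihydroxyflavones without catalyst. Ring C closes in the 6-exo-trig mode (phenol oxygen onto the ketone C=O), followed by dehydration of the hemiketal. No stereocentre is formed; the one in racemic 7 becomes the sp2 carbon C3, so the racemate serves. The step needs chromone rather than coumarin formation, which the acid-free ketene pathway secures by placing the ester carbon, not the ketone carbon, on the ring, and it needs no regiocontrol because the three ring carbons of 8 and the two ortho hydroxyls of 10 are equivalent. Benzoyl transfer to O5 or O7 in the melt would do no harm, since step 4 removes every benzoate.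

**Step 4**
Reactants: 11 3-(benzoyloxy)-4'-benzyloxy-5,7-dihydroxyflavone
Product: 12 4'-O-benzylkaempferol
Conditions: K2CO3 (2 equiv), MeOH–THF, rt, Ar; then 1 M HCl to pH 3
Reagents that add atoms: none
Why: Base-mediated transesterification (methanolysis) of an activated enol benzoate; the benzyl ether and chromone are inert, and exclusion of air should prevent autoxidation of the flavonolate.

**Step 5**
Reactants: 12 4'-O-benzylkaempferol
Product: 14 4'-O-benzylkaempferol 3,7-di-O-sulfate, via 7-monosulfate 13 (not isolated)
Conditions: SO3·pyridine (6 equiv), pyridine, 25 → 45 °C; aq. KHCO3, C18 chromatography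
Reagents that add atoms: sulfur trioxide–pyridine complex, O=S(=O)([O-])[n+]1ccccc1
Why: Phenol O-sulfation with an SO3–amine complex; the acidic 7-OH should react first (13), then the 3-OH, while the 5-OH is held in a six-membered hydrogen bond to the C4 carbonyl and the 4'-oxygen is benzylated, so the reaction should stop at the 3,7-disulfate.

**Step 6**
Reactants: 14 4'-O-benzylkaempferol 3,7-di-O-sulfate
Product: 15 kaempferol 3,7-di-O-sulfate
Conditions: H2 (1 atm), 10% Pd/C (palladium metal on carbon), MeOH–H2O, pH 7–8 (trace KHCO3), rt; filter; Dowex 50W (H+ form), 0 °C, freeze-dry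
Reagents that add atoms: none
Why: Catalytic hydrogenolysis of the benzylic C–O bond; aryl sulfate monoester salts are not reduced and are stable at near-neutral pH, and the tetrasubstituted C2=C3 bond of the chromone should resist hydrogenation under these mild conditions.

**Compound list**
1 | 1-[4-(benzyloxy)phenyl]ethan-1-one (4'-benzyloxyacetophenone) | CC(=O)c1ccc(OCc2ccccc2)cc1 | starting material
2 | diethyl carbonate | CCOC(=O)OCC | starting material
3 | sodium (Z)-1-[4-(benzyloxy)phenyl]-3-ethoxy-3-oxoprop-1-en-1-olate (sodium enolate of 4, not isolated) | [Na+].CCOC(=O)/C=C(\[O-])c1ccc(OCc2ccccc2)cc1 | intermediate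
4 | ethyl 3-[4-(benzyloxy)phenyl]-3-oxopropanoate | CCOC(=O)CC(=O)c1ccc(OCc2ccccc2)cc1 | intermediate
5 | dibenzoyl peroxide | O=C(OOC(=O)c1ccccc1)c1ccccc1 | starting material
6 | potassium (Z)-1-[4-(benzyloxy)phenyl]-3-ethoxy-3-oxoprop-1-en-1-olate (potassium enolate of 4, not isolated) | [K+].CCOC(=O)/C=C(\[O-])c1ccc(OCc2ccccc2)cc1 | intermediate
7 | racemic ethyl 2-(benzoyloxy)-3-[4-(benzyloxy)phenyl]-3-oxopropanoate | CCOC(=O)C(OC(=O)c1ccccc1)C(=O)c1ccc(OCc2ccccc2)cc1 | intermediate
8 | phloroglucinol (benzene-1,3,5-triol) | Oc1cc(O)cc(O)c1 | starting material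
9 | 3-[4-(benzyloxy)phenyl]-1,3-dioxoprop-1-en-2-yl benzoate (acylketene, not isolated) | O=C=C(OC(=O)c1ccccc1)C(=O)c1ccc(OCc2ccccc2)cc1 | intermediate
10 | racemic 1-[4-(benzyloxy)phenyl]-1,3-dioxo-3-(2,4,6-trihydroxyphenyl)propan-2-yl benzoate (not isolated) | O=C(c1ccc(OCc2ccccc2)cc1)C(OC(=O)c1ccccc1)C(=O)c1c(O)cc(O)cc1O | intermediate
11 | 3-(benzoyloxy)-4'-benzyloxy-5,7-dihydroxyflavone (2-[4-(benzyloxy)phenyl]-5,7-dihydroxy-4-oxo-4H-chromen-3-yl benzoate) | O=C(Oc1c(-c2ccc(OCc3ccccc3)cc2)oc2cc(O)cc(O)c2c1=O)c1ccccc1 | intermediate
12 | 4'-O-benzylkaempferol (2-[4-(benzyloxy)phenyl]-3,5,7-trihydroxy-4H-chromen-4-one) | O=c1c(O)c(-c2ccc(OCc3ccccc3)cc2)oc2cc(O)cc(O)c12 | intermediate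
13 | 4'-O-benzylkaempferol 7-O-sulfate (not isolated) | O=c1c(O)c(-c2ccc(OCc3ccccc3)cc2)oc2cc(OS(=O)(=O)O)cc(O)c12 | intermediate
14 | 4'-O-benzylkaempferol 3,7-di-O-sulfate | O=c1c(OS(=O)(=O)O)c(-c2ccc(OCc3ccccc3)cc2)oc2cc(OS(=O)(=O)O)cc(O)c12 | intermediate
15 | kaempferol 3,7-di-O-sulfate | O=c1c(OS(=O)(=O)O)c(-c2ccc(O)cc2)oc2cc(OS(=O)(=O)O)cc(O)c12 | target

**Totals**
Total step count: 6. Longest linear sequence: 6 steps (1 → 4 → 7 → 11 → 12 → 14 → 15); phloroglucinol 8 enters at step 3.

**Steps most likely to fail**

1. Step 3. The α-benzoyloxy ester is a little-tested member of the α-substituted aroylacetate class for this condensation. Several processes could compete in the melt: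
 - shift of the benzoyl group across the enediol of 7 onto the ketone-derived oxygen before ethanol is lost, which gives an α-keto ester that cannot close the chromone;
 - phenolysis of the benzoate by phloroglucinol;
 - thermal O-to-C migration of the benzyl group;
 - coumarin-type closure at the ketone carbon.

 Fallback, setting out from 4 and 8 and returning at 12: the unsubstituted ester 4 would be condensed with 8 in the same neat melt at 240 °C, the best-documented case of this condensation, to give 4'-O-benzylapigenin F1. Both free phenols would be capped with MOMCl and NaH in DMF to give 4'-benzyloxy-5,7-bis(methoxymethoxy)flavone F2. C3 would be lithiated with LDA in THF at −78 °C, trapped with B(OMe)3 and oxidised with H2O2/AcOH to give 4'-benzyloxy-3-hydroxy-5,7-bis(methoxymethoxy)flavone F3. HCl in MeOH would then remove both MOM groups to give 12. The C3 oxygen is installed after ring closure, so no acyloxy group has to survive the melt.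

2. Step 5. Sulfation may stall at the 3-OH or creep onto the 5-OH, giving regioisomeric ionic products that are hard to separate, and the 3-sulfate may hydrolyse during isolation.
 Fallback, setting out from 12 and returning at 14: 12 would be treated with 2,2,2-trichloroethyl chlorosulfate (2.5 equiv), Et3N and DMAP in THF to give the neutral diester 4'-O-benzylkaempferol 3,7-bis(2,2,2-trichloroethyl sulfate) F4, which can be purified on silica and have its regiochemistry checked. Zn dust and ammonium formate in MeOH would then remove both trichloroethyl groups by reductive β-elimination to give 14.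

3. Step 2. Proton exchange between product 7 and enolate 6 may lead to a second benzoyloxylation, and the peroxide may decompose in the basic medium.
 Fallback, setting out from 4 and returning at 7: diazo transfer with 4-acetamidobenzenesulfonyl azide and Et3N in MeCN would give ethyl 3-[4-(benzyloxy)phenyl]-2-diazo-3-oxopropanoate F5. Rh2(OAc)4 (1 mol %) with benzoic acid in CH2Cl2 at reflux would then give 7 by O–H insertion of the rhodium carbenoid, which introduces exactly one benzoyloxy group.

**Further compounds**
F1 | step 3 | 4'-O-benzylapigenin (2-[4-(benzyloxy)phenyl]-5,7-dihydroxy-4H-chromen-4-one) | O=c1cc(-c2ccc(OCc3ccccc3)cc2)oc2cc(O)cc(O)c12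
F2 | step 3 | 4'-benzyloxy-5,7-bis(methoxymethoxy)flavone | COCOc1cc(OCOC)c2c(=O)cc(-c3ccc(OCc4ccccc4)cc3)oc2c1
F3 | step 3 | 4'-benzyloxy-3-hydroxy-5,7-bis(methoxymethoxy)flavone | COCOc1cc(OCOC)c2c(=O)c(O)c(-c3ccc(OCc4ccccc4)cc3)oc2c1
F4 | step 5 | 4'-O-benzylkaempferol 3,7-bis(2,2,2-trichloroethyl sulfate) | O=c1c(OS(=O)(=O)OCC(Cl)(Cl)Cl)c(-c2ccc(OCc3ccccc3)cc2)oc2cc(OS(=O)(=O)OCC(Cl)(Cl)Cl)cc(O)c12
F5 | step 2 | ethyl 3-[4-(benzyloxy)phenyl]-2-diazo-3-oxopropanoate | CCOC(=O)C(=[N+]=[N-])C(=O)c1ccc(OCc2ccccc2)cc1
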